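**Retrosynthetic overview**
- The target is opened at both ring B prenyl groups: a double aromatic Claisen rearrangement of the 3',4'-bis(1,1-dimethylallyl) ether of the flavan installs them and unveils the catechol.
- Ring C is opened at O1–C8a: an Ullmann-type closure of a 1,3-diarylpropan-1-ol onto an aryl bromide uses the carbinol oxygen as nucleophile, so the C2 stereocenter is carried over unchanged.
- The C3–C4 bond is the key disconnection: a photochemical deaminative/deoxygenative coupling of a noradrenaline-derived pyridinium salt (radical at C3) with the N-tosylhydrazone of the ring A aldehyde (C4).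
- Ring B, C2 and C3 come from (R)-noradrenaline (Katritzky salt, then Pd-catalysed O-reverse-prenylation). Ring A comes from 2-bromo-4-hydroxybenzaldehyde (O-prenylation, then Claisen to the 1,1-dimethylallyl group).
- Ring order: rings A and B are bought as arenes; ring C is the only ring formed (step 6).

Assumption: (R)-noradrenaline free base, 2-bromo-4-hydroxybenzaldehyde, 2,4,6-triphenylpyrylium tetrafluoroborate and tert-butyl 2-methylbut-3-en-2-yl carbonate are taken as commercial.

Stereochemical note: the carbinol C–O bond of 1 is never broken. The descriptor changes from R (1–3) to S (9–13) only because CH2N outranks aryl whereas CH2C does not.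

**Step 1**
Reactants: 1 (R)-norepinephrine, 4-[(1R)-2-amino-1-hydroxyethyl]benzene-1,2-diol
Product: 2 1-[(2R)-2-(3,4-dihydroxyphenyl)-2-hydroxyethyl]-2,4,6-triphenylpyridin-1-ium tetrafluoroborate
Conditions: 2,4,6-triphenylpyrylium tetrafluoroborate (1.0 equiv), EtOH, Ar, 60 °C, 6 h; Et2O precipitation
Reagents that add atoms: 2,4,6-triphenylpyrylium tetrafluoroborate, c1ccc(cc1)-c1cc(-c2ccccc2)[o+]c(c1)-c1ccccc1.F[B-](F)(F)F
Why: Katritzky pyrylium-to-pyridinium condensation is selective for the primary amine over the phenolic and benzylic hydroxyls, turns the C–N bond into a redox-active radical precursor and masks nitrogen, while the bought carbinol stereocenter is not touched.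

**Step 2**
Reactants: 2 1-[(2R)-2-(3,4-dihydroxyphenyl)-2-hydroxyethyl]-2,4,6-triphenylpyridin-1-ium tetrafluoroborate
Product: 3 1-[(2R)-2-[3,4-bis(2-methylbut-3-en-2-yloxy)phenyl]-2-hydroxyethyl]-2,4,6-triphenylpyridin-1-ium tetrafluoroborate
Conditions: Pd(PPh3)4 (5 mol %), tert-butyl 2-methylbut-3-en-2-yl carbonate (4 equiv), 4 Å MS, THF/MeCN 3:1, 0 °C, 24 h
Reagents that add atoms: tert-butyl 2-methylbut-3-en-2-yl carbonate, C=CC(C)(C)OC(=O)OC(C)(C)C
Why: Tsuji–Trost O-allylation in which each phenoxide attacks the 1,1-dimethyl-π-allyl palladium intermediate at its substituted terminus under kinetic control at 0 °C; the aliphatic carbinol is not nucleophilic enough to compete and the stereocenter is not involved.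

**Step 3**
Reactants: 4 2-bromo-4-hydroxybenzaldehyde
Product: 5 2-bromo-4-[(3-methylbut-2-en-1-yl)oxy]benzaldehyde
Conditions: prenyl bromide (1.2 equiv), K2CO3 (1.5 equiv), DMF, 25 °C, 4 h
Reagents that add atoms: prenyl bromide (1-bromo-3-methylbut-2-ene), CC(C)=CCBr
Why: Williamson etherification of an acidic para-formyl phenol with a primary allylic bromide is fast and clean.

**Step 4**
Reactants: 5 2-bromo-4-[(3-methylbut-2-en-1-yl)oxy]benzaldehyde
Product: 6 2-bromo-4-hydroxy-5-(2-methylbut-3-en-2-yl)benzaldehyde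
Conditions: PhNEt2, Ar, sealed tube, 195 °C, 3 h
Reagents that add atoms: none
Why: Aromatic Claisen rearrangement ([3,3]) of the aryl prenyl ether delivers the 1,1-dimethylallyl group with allylic inversion to C5, the only accessible ortho carbon (C3 is flanked by bromine, the para carbon carries the formyl group), as in the analogous 2-methoxy series.

**Step 5**
Reactants: 3 1-[(2R)-2-[3,4-bis(2-methylbut-3-en-2-yloxy)phenyl]-2-hydroxyethyl]-2,4,6-triphenylpyridin-1-ium tetrafluoroborate; 6 2-bromo-4-hydroxy-5-(2-methylbut-3-en-2-yl)benzaldehyde; 7 4-methylbenzenesulfonohydrazide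
Product: 10 (1S)-1-[3,4-bis(2-methylbut-3-en-2-yloxy)phenyl]-3-[2-bromo-4-hydroxy-5-(2-methylbut-3-en-2-yl)phenyl]propan-1-ol, via N-tosylhydrazone 8 (not isolated), via N-alkyl-N'-tosylhydrazide 9 (not isolated)
Conditions: 6 (1.5 equiv), 7 (1.5 equiv), DMA, 40 °C, 1 h; then 3 (1.0 equiv), Hantzsch ester (2.5 equiv), 450 nm LEDs, Ar, 25 °C, 16 h; then K2CO3 (4 equiv), MeOH, 60 °C, 2 h
Reagents that add atoms: none
Why: Proposed new method: a deaminative–deoxygenative C(sp3)–C(sp3) coupling in which blue light excites the electron donor–acceptor complex of pyridinium 3 and Hantzsch ester, single-electron transfer and loss of 2,4,6-triphenylpyridine release the primary radical at C3, this nucleophilic radical adds to the C=N carbon of hydrazone 8 to give a stabilised hydrazinyl radical that is quenched by hydrogen-atom transfer from the Hantzsch ester (hydrazide 9), and carbonate then induces sulfinate loss and N2 extrusion from the resulting diazene to leave the C4 methylene; the closest known reaction types are the catalyst-free photochemical deaminative Giese alkylation of Katritzky salts and the photocatalytic addition of alkyl radicals to N-sulfonylhydrazones with base-induced denitrogenation, which have not been combined, and the adjacent carbinol stereocenter keeps its configuration because neither its C–O nor its C–H bond is touched.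

**Step 6**
Reactants: 10 (1S)-1-[3,4-bis(2-methylbut-3-en-2-yloxy)phenyl]-3-[2-bromo-4-hydroxy-5-(2-methylbut-3-en-2-yl)phenyl]propan-1-ol
Product: 11 (2S)-2-[3,4-bis(2-methylbut-3-en-2-yloxy)phenyl]-6-(2-methylbut-3-en-2-yl)-3,4-dihydro-2H-chromen-7-ol
Conditions: CuI (10 mol %), 3,4,7,8-tetramethyl-1,10-phenanthroline (20 mol %), Cs2CO3 (3 equiv), toluene, Ar, 80 °C, 16 h
Reagents that add atoms: none
Why: Intramolecular Ullmann-type copper-catalysed C–O coupling closes the six-membered ring C with the carbinol oxygen as nucleophile, so the C–O bond at the stereocenter is retained; copper does not ionise allyl aryl ethers, and 80 °C should keep Claisen rearrangement of the ring B ethers minor (any rearranged material converges in step 7).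

**Step 7**
Reactants: 11 (2S)-2-[3,4-bis(2-methylbut-3-en-2-yloxy)phenyl]-6-(2-methylbut-3-en-2-yl)-3,4-dihydro-2H-chromen-7-ol
Product: 13 (2S)-2-[3,4-dihydroxy-2,5-bis(3-methylbut-2-en-1-yl)phenyl]-6-(2-methylbut-3-en-2-yl)-3,4-dihydro-2H-chromen-7-ol, via mono-rearranged phenol 12 (not isolated)
Conditions: degassed toluene (0.02 M), Ar, sealed tube, 110 °C, 14 h
Reagents that add atoms: none
Why: Double aromatic Claisen rearrangement of the two aryl 1,1-dimethylallyl ethers sends the 4'-O group to C5' and the 3'-O group to C2', the only free ortho carbons, giving linear prenyl groups by allylic inversion; the neutral aprotic medium avoids quinone-methide opening of the benzylic ether, so C2 stays S.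

**Compound list**
1 | (R)-norepinephrine, 4-[(1R)-2-amino-1-hydroxyethyl]benzene-1,2-diol | O[C@H](c1ccc(O)c(O)c1)CN | starting material
2 | 1-[(2R)-2-(3,4-dihydroxyphenyl)-2-hydroxyethyl]-2,4,6-triphenylpyridin-1-ium tetrafluoroborate | O[C@H](c1ccc(O)c(O)c1)C[n+]2c(-c3ccccc3)cc(-c4ccccc4)cc2-c5ccccc5.F[B-](F)(F)F | intermediate
3 | 1-[(2R)-2-[3,4-bis(2-methylbut-3-en-2-yloxy)phenyl]-2-hydroxyethyl]-2,4,6-triphenylpyridin-1-ium tetrafluoroborate | O[C@H](c1ccc(OC(C)(C)C=C)c(OC(C)(C)C=C)c1)C[n+]2c(-c3ccccc3)cc(-c4ccccc4)cc2-c5ccccc5.F[B-](F)(F)F | intermediate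
4 | 2-bromo-4-hydroxybenzaldehyde | O=Cc1ccc(O)cc1Br | starting material
5 | 2-bromo-4-[(3-methylbut-2-en-1-yl)oxy]benzaldehyde | O=Cc1ccc(OCC=C(C)C)cc1Br | intermediate
6 | 2-bromo-4-hydroxy-5-(2-methylbut-3-en-2-yl)benzaldehyde | O=Cc1cc(C(C)(C)C=C)c(O)cc1Br | intermediate
7 | 4-methylbenzenesulfonohydrazide | Cc1ccc(cc1)S(=O)(=O)NN | starting material
8 | (E)-N'-{[2-bromo-4-hydroxy-5-(2-methylbut-3-en-2-yl)phenyl]methylidene}-4-methylbenzenesulfonohydrazide | Cc1ccc(cc1)S(=O)(=O)N/N=C/c1cc(C(C)(C)C=C)c(O)cc1Br | intermediate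
9 | N'-{(3S)-3-[3,4-bis(2-methylbut-3-en-2-yloxy)phenyl]-1-[2-bromo-4-hydroxy-5-(2-methylbut-3-en-2-yl)phenyl]-3-hydroxypropyl}-4-methylbenzenesulfonohydrazide (both epimers at C1, a center erased in the same pot) | O[C@H](c1ccc(OC(C)(C)C=C)c(OC(C)(C)C=C)c1)CC(NNS(=O)(=O)c1ccc(C)cc1)c1cc(C(C)(C)C=C)c(O)cc1Br | intermediate
10 | (1S)-1-[3,4-bis(2-methylbut-3-en-2-yloxy)phenyl]-3-[2-bromo-4-hydroxy-5-(2-methylbut-3-en-2-yl)phenyl]propan-1-ol | O[C@H](c1ccc(OC(C)(C)C=C)c(OC(C)(C)C=C)c1)CCc1cc(C(C)(C)C=C)c(O)cc1Br | intermediate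
11 | (2S)-2-[3,4-bis(2-methylbut-3-en-2-yloxy)phenyl]-6-(2-methylbut-3-en-2-yl)-3,4-dihydro-2H-chromen-7-ol | C=CC(C)(C)c1cc2c(cc1O)O[C@H](c1ccc(OC(C)(C)C=C)c(OC(C)(C)C=C)c1)CC2 | intermediate
12 | (2S)-2-[4-hydroxy-3-(2-methylbut-3-en-2-yloxy)-5-(3-methylbut-2-en-1-yl)phenyl]-6-(2-methylbut-3-en-2-yl)-3,4-dihydro-2H-chromen-7-ol | C=CC(C)(C)c1cc2c(cc1O)O[C@H](c1cc(CC=C(C)C)c(O)c(OC(C)(C)C=C)c1)CC2 | intermediate
13 | (2S)-2-[3,4-dihydroxy-2,5-bis(3-methylbut-2-en-1-yl)phenyl]-6-(2-methylbut-3-en-2-yl)-3,4-dihydro-2H-chromen-7-ol | C=CC(C)(C)c1cc2c(cc1O)O[C@H](c1cc(CC=C(C)C)c(O)c(O)c1CC=C(C)C)CC2 | target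

**Step count and risks**
Total steps: 7. Longest linear sequence: 5 (steps 1, 2, 5, 6, 7; the ring A branch through steps 3, 4, 5, 6, 7 is equally long).

Three steps most likely to fail:

Step 5 (the proposed new coupling). Risks are slow radical addition to an electron-rich aryl hydrazone and competing reduction of the radical to the hydrodeaminated ethyl arene. Fallback with known chemistry only, setting out from 1 and 6 and coming back at 10: 1 is N-protected with Fmoc-OSu (NaHCO3, dioxane/H2O) to N-Fmoc-(R)-norepinephrine F1; the etherification of step 2 (Pd(PPh3)4, tert-butyl 2-methylbut-3-en-2-yl carbonate, 0 °C) on F1 gives the N-Fmoc bis(1,1-dimethylallyl) ether F2; piperidine in DMF frees the primary amino alcohol F3; reductive amination of F3 with aldehyde 6 (MeOH, then NaBH4, 0 °C) gives the secondary benzylamine F4; nitrogen deletion of F4 with the anomeric amide N-(benzyloxy)-N-(pivaloyloxy)-4-(trifluoromethyl)benzamide (THF, 45 °C) excises the NH through an isodiazene that loses N2 and recombines in the solvent cage, forming the same C3–C4 bond and delivering 10.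

Step 6 (copper-catalysed ring closure). Risks are partial Claisen rearrangement of the ring B ethers at 80 °C, which would expose copper-binding catechol hydroxyls, and a sluggish electron-rich aryl bromide. Fallback setting out from 10 and coming back at 13, with the order of events reversed: 10 is heated first (degassed toluene, 110 °C) so that both ring B ethers rearrange, giving the bromo catechol carbinol F5; its three phenols are capped with allyl bromide (K2CO3, acetone, 56 °C; the aliphatic carbinol does not react) to give the tris(allyl ether) F6; with no thermally labile ether left, the Ullmann closure is run hot (CuI, 3,4,7,8-tetramethyl-1,10-phenanthroline, Cs2CO3, toluene, 110 °C) to the tris-O-allyl flavan F7; Pd(PPh3)4 and morpholine (THF, 25 °C) remove the three allyl groups under neutral conditions to give 13.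

Step 7 (double Claisen). Risks are migration of an allyl group onto the neighbouring oxygen-bearing carbon followed by intramolecular Diels–Alder trapping by the second allyl ether (caged adducts), and para migration from the hindered 3'-O ether. Fallback setting out from 11 and coming back at 12, with one ether handled at a time: Pd(PPh3)4 and morpholine (THF, 25 °C) strip both tertiary allyl groups from 11 to give the catechol flavan F8; one equivalent of the carbonate with Pd(PPh3)4 at 0 °C etherifies a single catechol oxygen, drawn as the 4'-O mono-ether F9 (the 3'-O isomer converges); warming (toluene, 100 °C) rearranges it, now next to a free hydroxyl and no second allyl ether, to the 5'-prenyl catechol F10; a second etherification goes to the less hindered 3'-OH and gives 12, which rearranges to 13 as in step 7. No intermediate carries two adjacent allyl ethers, which removes the Diels–Alder pathway; it does not change the C2' versus para selectivity of the last migration.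

**Further compounds**
F1 | step 5 | (9H-fluoren-9-yl)methyl N-[(2R)-2-(3,4-dihydroxyphenyl)-2-hydroxyethyl]carbamate | O[C@H](c1ccc(O)c(O)c1)CNC(=O)OCC1c2ccccc2-c2ccccc12
F2 | step 5 | (9H-fluoren-9-yl)methyl N-[(2R)-2-[3,4-bis(2-methylbut-3-en-2-yloxy)phenyl]-2-hydroxyethyl]carbamate | O[C@H](c1ccc(OC(C)(C)C=C)c(OC(C)(C)C=C)c1)CNC(=O)OCC1c2ccccc2-c2ccccc12
F3 | step 5 | (1R)-2-amino-1-[3,4-bis(2-methylbut-3-en-2-yloxy)phenyl]ethan-1-ol | O[C@H](c1ccc(OC(C)(C)C=C)c(OC(C)(C)C=C)c1)CN
F4 | step 5 | (1R)-1-[3,4-bis(2-methylbut-3-en-2-yloxy)phenyl]-2-({[2-bromo-4-hydroxy-5-(2-methylbut-3-en-2-yl)phenyl]methyl}amino)ethan-1-ol | O[C@H](c1ccc(OC(C)(C)C=C)c(OC(C)(C)C=C)c1)CNCc1cc(C(C)(C)C=C)c(O)cc1Br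
F5 | step 6 | (1S)-3-[2-bromo-4-hydroxy-5-(2-methylbut-3-en-2-yl)phenyl]-1-[3,4-dihydroxy-2,5-bis(3-methylbut-2-en-1-yl)phenyl]propan-1-ol | O[C@H](c1cc(CC=C(C)C)c(O)c(O)c1CC=C(C)C)CCc1cc(C(C)(C)C=C)c(O)cc1Br
F6 | step 6 | (1S)-1-[3,4-bis(allyloxy)-2,5-bis(3-methylbut-2-en-1-yl)phenyl]-3-[4-(allyloxy)-2-bromo-5-(2-methylbut-3-en-2-yl)phenyl]propan-1-ol | O[C@H](c1cc(CC=C(C)C)c(OCC=C)c(OCC=C)c1CC=C(C)C)CCc1cc(C(C)(C)C=C)c(OCC=C)cc1Br
F7 | step 6 | (2S)-7-(allyloxy)-2-[3,4-bis(allyloxy)-2,5-bis(3-methylbut-2-en-1-yl)phenyl]-6-(2-methylbut-3-en-2-yl)-3,4-dihydro-2H-chromene | C=CC(C)(C)c1cc2c(cc1OCC=C)O[C@H](c1cc(CC=C(C)C)c(OCC=C)c(OCC=C)c1CC=C(C)C)CC2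
F8 | step 7 | 4-[(2S)-7-hydroxy-6-(2-methylbut-3-en-2-yl)-3,4-dihydro-2H-chromen-2-yl]benzene-1,2-diol | C=CC(C)(C)c1cc2c(cc1O)O[C@H](c1ccc(O)c(O)c1)CC2
F9 | step 7 | (2S)-2-[3-hydroxy-4-(2-methylbut-3-en-2-yloxy)phenyl]-6-(2-methylbut-3-en-2-yl)-3,4-dihydro-2H-chromen-7-ol | C=CC(C)(C)c1cc2c(cc1O)O[C@H](c1ccc(OC(C)(C)C=C)c(O)c1)CC2
F10 | step 7 | 4-[(2S)-7-hydroxy-6-(2-methylbut-3-en-2-yl)-3,4-dihydro-2H-chromen-2-yl]-6-(3-methylbut-2-en-1-yl)benzene-1,2-diol | C=CC(C)(C)c1cc2c(cc1O)O[C@H](c1cc(CC=C(C)C)c(O)c(O)c1)CC2
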